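**Assumption:** the target has no stereocentre and no stereogenic double bond, so "single enantiomer" means the one achiral compound; 1, 2, 5, 6 and 9 are taken as catalogue chemicals.

**Retrosynthetic overview**
1. Target 12 ⇐ tert-butyl ester 11 by acidolysis in the last step.
2. Key disconnection: the depside aryl C–O bond at C4 of ring B. 11 ⇐ free salicylic acid 4 + arene 8 by one-pot C–H borylation and copper-mediated acyloxylation, so ring B never carries a phenol.
3. Both 2-oxoheptyl chains ⇐ lateral (benzylic) lithiation of o-toluic acid derivatives 1 and 7, acylated with Weinreb amide 2.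
4. 4 ⇐ 3 by chelation-controlled ortho-demethylation; 7 ⇐ acid 5 by tert-butyl esterification.
5. No ring is formed: rings A and B are both bought as benzoic acids 1 and 5.

**Route**

Step 1
Reactants: 1 2,4-dimethoxy-6-methylbenzoic acid; 2 N-methoxy-N-methylhexanamide
Product: 3 2,4-dimethoxy-6-(2-oxoheptyl)benzoic acid
Conditions: LiN(iPr)2 (2.5 equiv), THF, −78 → 0 °C, 1 h; then 2 (1.2 equiv), −78 → −20 °C; cold 1 M HCl to pH 3, acid–base extraction
Reagents that add atoms: N-methoxy-N-methylhexanamide (2), CCCCCC(=O)N(C)OC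
Why: Lateral lithiation of the o-toluate dianion followed by Weinreb ketone synthesis; the chelated tetrahedral adduct prevents over-addition and keeps the acidic benzyl ketone masked until the quench.

Step 2
Reactants: 3 2,4-dimethoxy-6-(2-oxoheptyl)benzoic acid
Product: 4 2-hydroxy-4-methoxy-6-(2-oxoheptyl)benzoic acid
Conditions: BCl3 (2.5 equiv), CH2Cl2, −78 → −10 °C, 1 h; ice-water quench, extract cold
Reagents that add atoms: none
Why: Chelation-controlled Lewis-acid ether cleavage: boron bound to the carboxyl group cleaves only the ortho methoxy group through a six-membered chelate, leaving the 4-OMe, the ketone and the acid untouched at low temperature.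

Step 3
Reactants: 5 2-methoxy-6-methylbenzoic acid; 6 tert-butyl 2,2,2-trichloroacetimidate
Product: 7 tert-butyl 2-methoxy-6-methylbenzoate
Conditions: 6 (2.0 equiv), BF3·OEt2 (5 mol%), CH2Cl2–cyclohexane, 0 °C → rt
Reagents that add atoms: tert-butyl 2,2,2-trichloroacetimidate (6), CC(C)(C)OC(=N)C(Cl)(Cl)Cl
Why: Imidate esterification: the carboxyl oxygen is alkylated by the tert-butyl cation released from the protonated imidate, which avoids attack at the hindered di-ortho-substituted carbonyl carbon.

Step 4
Reactants: 7 tert-butyl 2-methoxy-6-methylbenzoate; 2 N-methoxy-N-methylhexanamide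
Product: 8 tert-butyl 2-methoxy-6-(2-oxoheptyl)benzoate
Conditions: LiN(iPr)2 (1.3 equiv), THF, −78 °C, 45 min; then 2 (1.2 equiv), −78 → −40 °C; sat. aq. NH4Cl
Reagents that add atoms: N-methoxy-N-methylhexanamide (2), CCCCCC(=O)N(C)OC
Why: Lateral lithiation of the o-toluate ester (the bulky tert-butyl ester suppresses self-condensation) followed by Weinreb ketone synthesis.

Step 5
Reactants: 8 tert-butyl 2-methoxy-6-(2-oxoheptyl)benzoate; 9 bis(pinacolato)diboron; 4 2-hydroxy-4-methoxy-6-(2-oxoheptyl)benzoic acid
Product: 11 tert-butyl 4-{[2-hydroxy-4-methoxy-6-(2-oxoheptyl)benzoyl]oxy}-2-methoxy-6-(2-oxoheptyl)benzoate, via aryl pinacolboronate 10 (not isolated)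
Conditions: [Ir(OMe)(cod)]2 (1.5 mol%), 4,4'-di-tert-butyl-2,2'-bipyridine (3 mol%), 9 (1.0 equiv), THF, 80 °C, 12 h; evaporate; then 4 (1.1 equiv), Cu(OTf)2 (2.2 equiv), K2CO3 (1.0 equiv), pyridine (4 equiv), 4 Å MS, MeCN, 50 °C, Ar
Reagents that add atoms: 2-hydroxy-4-methoxy-6-(2-oxoheptyl)benzoic acid (4), CCCCCC(=O)Cc1cc(OC)cc(O)c1C(=O)O; bis(pinacolato)diboron (9), CC1(C)OB(OC1(C)C)B1OC(C)(C)C(C)(C)O1 (supplies only the boryl group of 10, which is lost again)
Why: Proposed new method: a formal meta C–H acyloxylation that builds the depside at oxygen: the trivalent iridium tris-boryl catalyst borylates the only C–H without an ortho substituent (C4 of the 1,2,3-trisubstituted ring B) to give 10; the aryl group then transmetalates from boron to the divalent copper carboxylate of 4, a second divalent copper oxidises this to an aryl–trivalent copper carboxylate, and C–O reductive elimination gives the aryl ester and monovalent copper; because the bond forms at the carboxylate oxygen, the di-ortho-substituted acyl carbon never passes through a tetrahedral intermediate, K2CO3 ionises only the carboxyl group while the hydrogen-bonded 2-OH stays neutral, and running under argon with stoichiometric copper avoids aerobic oxidation of the benzyl ketones; the closest known reactions are the Chan–Lam O-arylation of carboxylic acids with arylboronic acids and one-pot C–H borylation/copper-mediated functionalisation, neither shown for an in-situ pinacol boronate with a hindered free salicylic acid.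

Step 6
Reactants: 11 tert-butyl 4-{[2-hydroxy-4-methoxy-6-(2-oxoheptyl)benzoyl]oxy}-2-methoxy-6-(2-oxoheptyl)benzoate
Product: 12 4-{[2-hydroxy-4-methoxy-6-(2-oxoheptyl)benzoyl]oxy}-2-methoxy-6-(2-oxoheptyl)benzoic acid
Conditions: TFA–CH2Cl2 (1:4), 0 °C, 1–2 h; evaporate cold with toluene
Reagents that add atoms: none
Why: tert-Butyl ester acidolysis (E1 loss of isobutene, helped by strain relief in the di-ortho-substituted ester); the depside aryl ester, both ketones and the methyl ethers are inert to anhydrous TFA at 0 °C.

**Compound list**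
1 | 2,4-dimethoxy-6-methylbenzoic acid | Cc1cc(OC)cc(OC)c1C(=O)O | starting material
2 | N-methoxy-N-methylhexanamide | CCCCCC(=O)N(C)OC | starting material
3 | 2,4-dimethoxy-6-(2-oxoheptyl)benzoic acid | CCCCCC(=O)Cc1cc(OC)cc(OC)c1C(=O)O | intermediate
4 | 2-hydroxy-4-methoxy-6-(2-oxoheptyl)benzoic acid | CCCCCC(=O)Cc1cc(OC)cc(O)c1C(=O)O | intermediate
5 | 2-methoxy-6-methylbenzoic acid | Cc1cccc(OC)c1C(=O)O | starting material
6 | tert-butyl 2,2,2-trichloroacetimidate | CC(C)(C)OC(=N)C(Cl)(Cl)Cl | starting material
7 | tert-butyl 2-methoxy-6-methylbenzoate | Cc1cccc(OC)c1C(=O)OC(C)(C)C | intermediate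
8 | tert-butyl 2-methoxy-6-(2-oxoheptyl)benzoate | CCCCCC(=O)Cc1cccc(OC)c1C(=O)OC(C)(C)C | intermediate
9 | bis(pinacolato)diboron | CC1(C)OB(OC1(C)C)B1OC(C)(C)C(C)(C)O1 | starting material
10 | tert-butyl 2-methoxy-6-(2-oxoheptyl)-4-(4,4,5,5-tetramethyl-1,3,2-dioxaborolan-2-yl)benzoate | CCCCCC(=O)Cc1cc(B2OC(C)(C)C(C)(C)O2)cc(OC)c1C(=O)OC(C)(C)C | intermediate
11 | tert-butyl 4-{[2-hydroxy-4-methoxy-6-(2-oxoheptyl)benzoyl]oxy}-2-methoxy-6-(2-oxoheptyl)benzoate | CCCCCC(=O)Cc1cc(OC)cc(O)c1C(=O)Oc1cc(CC(=O)CCCCC)c(C(=O)OC(C)(C)C)c(OC)c1 | intermediate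
12 | 4-{[2-hydroxy-4-methoxy-6-(2-oxoheptyl)benzoyl]oxy}-2-methoxy-6-(2-oxoheptyl)benzoic acid | CCCCCC(=O)Cc1cc(OC)cc(O)c1C(=O)Oc1cc(CC(=O)CCCCC)c(C(=O)O)c(OC)c1 | target

**Totals**
Total step count: 6. Longest linear sequence: 4 steps (5 → 7 → 8 → 11 → 12, or equally 1 → 3 → 4 → 11 → 12).

**Three steps most likely to fail**

Step 5 (the new C–H borylation/acyloxylation). Possible failures are O-arylation of the free 2-OH of 4, copper chelation by the salicylate, slow transmetalation of the pinacol boronate, or Lewis-acid lactonisation of 4. The fallback uses known chemistry and sets out from 8. The same iridium-catalysed borylation gives 10, which is oxidised in the same pot with NaBO3·4H2O in THF–H2O to tert-butyl 4-hydroxy-2-methoxy-6-(2-oxoheptyl)benzoate F1. F1 is then esterified with acid 4 by dicyclohexylcarbodiimide in dry toluene at 0 °C → rt; the only phenol on ring B is the 4-OH, and the 2-OH of 4 is hydrogen-bonded. This comes back to the route at 11 at the cost of one extra step.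

Step 2 (BCl3 on the free keto acid). The activated acyloxyborane may be trapped by the ketone enol and close to the isocoumarin instead of giving 4. The fallback sets out from 3 and makes that ring closure deliberate. Ac2O at reflux gives 6,8-dimethoxy-3-pentyl-1H-isochromen-1-one F2. BCl3 in CH2Cl2 (−78 → 0 °C) then cleaves the 8-OMe peri to the lactone carbonyl to give 8-hydroxy-6-methoxy-3-pentyl-1H-isochromen-1-one F3. KOH in EtOH–H2O opens the enol lactone, and cold acidification to pH 3 returns to the route at 4 (two extra steps).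

Step 1 (lateral lithiation of the electron-rich free acid as its dianion). Metalation may be incomplete, ring lithiation may compete, and the lithium carboxylate may be poorly soluble. The fallback sets out from 1. MeI/K2CO3 in DMF gives methyl 2,4-dimethoxy-6-methylbenzoate F4 (also purchasable). Classical ester-anion chemistry (LiN(iPr)2, THF, −78 °C, then 2) gives methyl 2,4-dimethoxy-6-(2-oxoheptyl)benzoate F5. KOH in EtOH–H2O at reflux saponifies the hindered ester with help from the neighbouring ketone enolate, and cold acidification comes back to the route at 3 (two extra steps).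

**Further compounds**
F1 | step 5 | tert-butyl 4-hydroxy-2-methoxy-6-(2-oxoheptyl)benzoate | CCCCCC(=O)Cc1cc(O)cc(OC)c1C(=O)OC(C)(C)C
F2 | step 2 | 6,8-dimethoxy-3-pentyl-1H-isochromen-1-one | CCCCCC1=Cc2cc(OC)cc(OC)c2C(=O)O1
F3 | step 2 | 8-hydroxy-6-methoxy-3-pentyl-1H-isochromen-1-one | CCCCCC1=Cc2cc(OC)cc(O)c2C(=O)O1
F4 | step 1 | methyl 2,4-dimethoxy-6-methylbenzoate | Cc1cc(OC)cc(OC)c1C(=O)OC
F5 | step 1 | methyl 2,4-dimethoxy-6-(2-oxoheptyl)benzoate | CCCCCC(=O)Cc1cc(OC)cc(OC)c1C(=O)OC
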